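**Retrosynthetic overview**
1. Target 9 ⇒ perketal-protected chalcone 8 by acid hydrolysis in the last step, so the free hydroperoxide never meets base; 8 ⇒ Claisen–Schmidt disconnection into aryl methyl ketone 6 and 4-hydroxybenzaldehyde 7.
2. 6 ⇒ 4-O-methylation of 5 ⇒ aryl C3–CH2 bond: C-alkylation of 2,4-dihydroxyacetophenone 4 with the chiral C10 allylic chloride 3.
3. 3 ⇒ geranyl chloride 1 + O2: catalytic asymmetric Schenck-type allylic hydroperoxidation of the 6,7-alkene sets the only stereocenter (R) and is capped in the same flask as a perketal. It is done first because in 1 the 6,7-alkene is the only easily oxidised group.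
4. No ring is formed; both benzene rings are bought.

Assumption: the chiral pyrylium imidodiphosphorimidate (IDPi) salt is made beforehand by ion exchange and is not counted as a step; of its two antipodes the one that gives the (R)-hydroperoxide is used.

**Route**

Step 1
Reactants: 1 geranyl chloride [(2E)-1-chloro-3,7-dimethylocta-2,6-diene]
Product: 3 (3R,6E)-8-chloro-3-[(2-methoxypropan-2-yl)peroxy]-2,6-dimethylocta-1,6-diene, via allylic hydroperoxide 2 (not isolated)
Conditions: O2 (1 atm), 2,4,6-triphenylpyrylium IDPi salt (3 mol %), CH2Cl2, 420 nm LED, −78 °C; then 2-methoxypropene, PPTS (5 mol %), −78 to 0 °C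
Reagents that add atoms: dioxygen O=O; 2-methoxypropene COC(C)=C
Why: Proposed new method: a Schenck-ene-type aerobic allylic hydroperoxidation run by asymmetric counteranion-directed photoredox catalysis, in which the excited pyrylium oxidises only the electron-rich 6,7-alkene (the 2,3-alkene is deactivated by the allylic chloride) to a radical cation held in a contact ion pair by the confined, non-basic chiral anion; dioxygen bonds to the less substituted C6 on the face the anion leaves open (Re face, giving R; enantio-determining), the tertiary C7 cation loses a methyl proton to give the isopropenyl group (hence the secondary and not the tertiary hydroperoxide), and the pyranyl radical reduces the allylperoxyl radical to close a redox-neutral cycle; the closest known reactions are the racemic singlet-oxygen Schenck ene reaction, electron-transfer photooxygenation of alkenes, anti-Markovnikov capture of alkene radical cations, and chiral-anion-paired photoredox radical-cation cycloadditions; the hydroperoxide 2 is then capped by acid-catalysed addition to the enol ether (perketal formation).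

Step 2
Reactants: 3 (3R,6E)-8-chloro-3-[(2-methoxypropan-2-yl)peroxy]-2,6-dimethylocta-1,6-diene; 4 2,4-dihydroxyacetophenone
Product: 5 1-{2,4-dihydroxy-3-[(2E,6R)-6-[(2-methoxypropan-2-yl)peroxy]-3,7-dimethylocta-2,7-dien-1-yl]phenyl}ethan-1-one
Conditions: 4 (3 equiv), 10% aq KOH, KI (10 mol %), 0 °C to rt, 24 h
Reagents that add atoms: none
Why: Phenoxide C-alkylation (SN2 allylation without allylic shift): in water the phenoxide oxygens are solvated, so the doubly activated ring carbon between them attacks the primary allylic chloride, as in the known C-geranylation of this ketone; the base-stable perketal and its stereocenter are untouched.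

Step 3
Reactants: 5 1-{2,4-dihydroxy-3-[(2E,6R)-6-[(2-methoxypropan-2-yl)peroxy]-3,7-dimethylocta-2,7-dien-1-yl]phenyl}ethan-1-one
Product: 6 1-{2-hydroxy-4-methoxy-3-[(2E,6R)-6-[(2-methoxypropan-2-yl)peroxy]-3,7-dimethylocta-2,7-dien-1-yl]phenyl}ethan-1-one
Conditions: MeI (1.1 equiv), K2CO3 (1.2 equiv), acetone, rt
Reagents that add atoms: iodomethane CI
Why: Williamson ether synthesis; only the free 4-hydroxyl is methylated because the 2-hydroxyl is tied up in the hydrogen bond to the acetyl carbonyl.

Step 4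
Reactants: 6 1-{2-hydroxy-4-methoxy-3-[(2E,6R)-6-[(2-methoxypropan-2-yl)peroxy]-3,7-dimethylocta-2,7-dien-1-yl]phenyl}ethan-1-one; 7 4-hydroxybenzaldehyde
Product: 8 (2E)-1-{2-hydroxy-4-methoxy-3-[(2E,6R)-6-[(2-methoxypropan-2-yl)peroxy]-3,7-dimethylocta-2,7-dien-1-yl]phenyl}-3-(4-hydroxyphenyl)prop-2-en-1-one
Conditions: KOH (50% aq), EtOH, argon, rt, 48 h
Reagents that add atoms: none
Why: Claisen–Schmidt (crossed aldol) condensation with E1cB dehydration gives the thermodynamic E-enone; the peroxide is masked as a dialkyl perketal, so no peroxy anion is present that could epoxidise the enone.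

Step 5
Reactants: 8 (2E)-1-{2-hydroxy-4-methoxy-3-[(2E,6R)-6-[(2-methoxypropan-2-yl)peroxy]-3,7-dimethylocta-2,7-dien-1-yl]phenyl}-3-(4-hydroxyphenyl)prop-2-en-1-one
Product: 9 (2E)-1-{3-[(2E,6R)-6-hydroperoxy-3,7-dimethylocta-2,7-dien-1-yl]-2-hydroxy-4-methoxyphenyl}-3-(4-hydroxyphenyl)prop-2-en-1-one (CNP0163229.1)
Conditions: AcOH/THF/H2O (4:2:1), rt
Reagents that add atoms: none
Why: Acid-catalysed perketal (acetal) hydrolysis breaks only the ketal C–O bond, so the O–O bond and the C6 configuration are retained and the free hydroperoxide is released.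

**Compound list**
1 | geranyl chloride, (2E)-1-chloro-3,7-dimethylocta-2,6-diene | CC(C)=CCC/C(C)=C/CCl | starting material
2 | (3R,6E)-8-chloro-2,6-dimethylocta-1,6-dien-3-yl hydroperoxide | C=C(C)[C@@H](CC/C(C)=C/CCl)OO | intermediate
3 | (3R,6E)-8-chloro-3-[(2-methoxypropan-2-yl)peroxy]-2,6-dimethylocta-1,6-diene | C=C(C)[C@@H](CC/C(C)=C/CCl)OOC(C)(C)OC | intermediate
4 | 2,4-dihydroxyacetophenone | CC(=O)c1ccc(O)cc1O | starting material
5 | 1-{2,4-dihydroxy-3-[(2E,6R)-6-[(2-methoxypropan-2-yl)peroxy]-3,7-dimethylocta-2,7-dien-1-yl]phenyl}ethan-1-one | C=C(C)[C@@H](CC/C(C)=C/Cc1c(O)ccc(C(C)=O)c1O)OOC(C)(C)OC | intermediate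
6 | 1-{2-hydroxy-4-methoxy-3-[(2E,6R)-6-[(2-methoxypropan-2-yl)peroxy]-3,7-dimethylocta-2,7-dien-1-yl]phenyl}ethan-1-one | C=C(C)[C@@H](CC/C(C)=C/Cc1c(OC)ccc(C(C)=O)c1O)OOC(C)(C)OC | intermediate
7 | 4-hydroxybenzaldehyde | O=Cc1ccc(O)cc1 | starting material
8 | (2E)-1-{2-hydroxy-4-methoxy-3-[(2E,6R)-6-[(2-methoxypropan-2-yl)peroxy]-3,7-dimethylocta-2,7-dien-1-yl]phenyl}-3-(4-hydroxyphenyl)prop-2-en-1-one | C=C(C)[C@@H](CC/C(C)=C/Cc1c(OC)ccc(C(=O)/C=C/c2ccc(O)cc2)c1O)OOC(C)(C)OC | intermediate
9 | (2E)-1-{3-[(2E,6R)-6-hydroperoxy-3,7-dimethylocta-2,7-dien-1-yl]-2-hydroxy-4-methoxyphenyl}-3-(4-hydroxyphenyl)prop-2-en-1-one | C=C(C)[C@@H](CC/C(C)=C/Cc1c(OC)ccc(C(=O)/C=C/c2ccc(O)cc2)c1O)OO | target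

**Step count and risks**
Total steps: 5 (hydroperoxide 2 is made and capped in one flask). Longest linear sequence: 5 steps (1 → 3 → 5 → 6 → 8 → 9).

Steps most likely to fail:

Step 1 (the proposed new reaction). The radical cation may lose a proton before C–O bond formation, giving an allyl radical and racemic or regioisomeric peroxides. A dioxetane may form and cleave. Any singlet oxygen formed gives racemic background. The ion pair may give low enantioselectivity. The fallback sets out from 1 and comes back at 2. Methylene-blue-sensitised photooxygenation of 1 (O2, CH2Cl2, red LED, 0 °C; the classical singlet-oxygen Schenck ene reaction) gives, after chromatography, racemic (6E)-8-chloro-2,6-dimethylocta-1,6-dien-3-yl hydroperoxide F1 beside the tertiary regioisomer (3E,6E)-8-chloro-2,6-dimethylocta-3,6-dien-2-yl hydroperoxide F2. Preparative HPLC on a cellulose tris(3,5-dimethylphenylcarbamate) phase splits F1 into 2 and its antipode (3S,6E)-8-chloro-2,6-dimethylocta-1,6-dien-3-yl hydroperoxide F3, which is discarded. Compound 2 is then capped with 2-methoxypropene/PPTS as in the second half of step 1 to give 3.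

Step 2. The C-alkylation is only moderately regioselective (C5- and O-alkylation, hydrolysis of the chloride), and it spends the chiral chloride. The fallback sets out from 4 and 3 and comes back at 6, so step 3 is skipped. Iodination of 4 (I2, HIO3, aq EtOH) gives 1-(2,4-dihydroxy-3-iodophenyl)ethan-1-one F4. MeI/K2CO3 in acetone methylates its free 4-hydroxyl to 1-(2-hydroxy-3-iodo-4-methoxyphenyl)ethan-1-one F5. Stannylation (Bu3SnSnBu3, Pd(PPh3)4, toluene, 100 °C) gives 1-[2-hydroxy-4-methoxy-3-(tributylstannyl)phenyl]ethan-1-one F6. Stille coupling of F6 with 3 (Pd2(dba)3, AsPh3, DMF, 45 °C; phosphine-free to spare the O–O bond) joins the ring carbon to the primary allylic terminus and gives 6 regiospecifically.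

Step 4. The phenoxide of 7 deactivates the aldehyde, so the condensation may stall or give flavanone on long standing. The fallback sets out from 6 and 7 and comes back at 9. Compound 7 is protected with 3,4-dihydro-2H-pyran/PPTS as 4-(tetrahydro-2H-pyran-2-yloxy)benzaldehyde F7. Condensation of F7 with 6 (Ba(OH)2·8H2O, EtOH, rt) gives (2E)-1-{2-hydroxy-4-methoxy-3-[(2E,6R)-6-[(2-methoxypropan-2-yl)peroxy]-3,7-dimethylocta-2,7-dien-1-yl]phenyl}-3-[4-(tetrahydro-2H-pyran-2-yloxy)phenyl]prop-2-en-1-one F8 (epimers at the acetal carbon). The AcOH/THF/H2O treatment of step 5, run at 40 °C, removes the tetrahydropyranyl ether and the perketal together and gives 9.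

**Further compounds**
F1 | step 1 | racemic (6E)-8-chloro-2,6-dimethylocta-1,6-dien-3-yl hydroperoxide | C=C(C)C(CC/C(C)=C/CCl)OO
F2 | step 1 | (3E,6E)-8-chloro-2,6-dimethylocta-3,6-dien-2-yl hydroperoxide | CC(C)(OO)/C=C/C/C(C)=C/CCl
F3 | step 1 | (3S,6E)-8-chloro-2,6-dimethylocta-1,6-dien-3-yl hydroperoxide | C=C(C)[C@H](CC/C(C)=C/CCl)OO
F4 | step 2 | 1-(2,4-dihydroxy-3-iodophenyl)ethan-1-one | CC(=O)c1ccc(O)c(I)c1O
F5 | step 2 | 1-(2-hydroxy-3-iodo-4-methoxyphenyl)ethan-1-one | COc1ccc(C(C)=O)c(O)c1I
F6 | step 2 | 1-[2-hydroxy-4-methoxy-3-(tributylstannyl)phenyl]ethan-1-one | CCCC[Sn](CCCC)(CCCC)c1c(OC)ccc(C(C)=O)c1O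
F7 | step 4 | 4-(tetrahydro-2H-pyran-2-yloxy)benzaldehyde | O=Cc1ccc(OC2CCCCO2)cc1
F8 | step 4 | (2E)-1-{2-hydroxy-4-methoxy-3-[(2E,6R)-6-[(2-methoxypropan-2-yl)peroxy]-3,7-dimethylocta-2,7-dien-1-yl]phenyl}-3-[4-(tetrahydro-2H-pyran-2-yloxy)phenyl]prop-2-en-1-one | C=C(C)[C@@H](CC/C(C)=C/Cc1c(OC)ccc(C(=O)/C=C/c2ccc(OC3CCCCO3)cc2)c1O)OOC(C)(C)OC
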